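**Retrosynthetic overview**

1. The target (guaiane numbering) is reached from a cis-fused 1-hydroxyguaian-6-one acetonide by C4=C5 dehydrogenation, hydroxyl-directed C6 reduction, C3 allylic oxidation, C8 angeloylation and C11 acetylation.
2. Feature used: the β-hydroxy ketone array C1(OH)–C5–C6(=O) is an aldol retron that spans the ten-membered ring C1–C10, and C1, C6, C7, C8, C9 and C10 (with the C10 methyl and the three-carbon unit on C7) form a p-menthane ring as soon as C1 and C6 are joined.
3. Key disconnections: C1–C5 (transannular Mukaiyama aldol, closes rings A and B) and C3–C4 with reconnection of C1–C6 (anionic oxy-Cope), leading back to a 1-vinyl-2-(E)-propenyl-2-silyloxycyclohexanol.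
4. That cyclohexane comes from a C6 ketone plus a propenylcerium reagent, and a C1 vinyl carbinol made from a spiro-epoxide (oxygen delivered from the open face) plus a sulfonium ylide; ring carbons and C7 come from (R)-carvone (hydration, C8 allylic oxidation, all-cis hydrogenation).
5. Ring order: six-membered carbocycle (from carvone), then the ten-membered ring (oxy-Cope), then rings A (five) and B (seven) together in the aldol step.

Key step: step 17

Remark: all ring carbons carry their guaiane numbers throughout (carvone C1, C2, C3, C4, C5, C6 = guaiane C1, C10, C9, C8, C7, C6; C11 = side-chain carbinol carbon); "lower face" is the face that carries the C7 side chain, "upper face" the other.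

**Route**

Step 1
Reactants: 1 (R)-carvone
Product: 2 (5R)-5-(2-hydroxypropan-2-yl)-2-methylcyclohex-2-en-1-one
Conditions: 50% aq. H2SO4, 0 °C to rt
Reagents that add atoms: water, O
Why: Acid-catalysed Markovnikov hydration of the 1,1-disubstituted isopropenyl alkene through its tertiary cation leaves the electron-poor enone alkene and the C7 stereocentre untouched.

Step 2
Reactants: 2 (5R)-5-(2-hydroxypropan-2-yl)-2-methylcyclohex-2-en-1-one
Product: 3 (1R,5R)-5-(2-hydroxypropan-2-yl)-2-methylcyclohex-2-en-1-ol
Conditions: NaBH4, CeCl3·7H2O, MeOH, −78 °C to 0 °C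
Reagents that add atoms: none
Why: Luche 1,2-reduction with axial hydride delivery to the half-chair enone should give the C1 hydroxyl on the lower face (cis to the C7 side chain), a temporary centre that only masks the ketone.

Step 3
Reactants: 3 (1R,5R)-5-(2-hydroxypropan-2-yl)-2-methylcyclohex-2-en-1-ol
Product: 4 C1 tert-butyldimethylsilyl ether of 3 with free C11 hydroxyl
Conditions: TBSCl, imidazole, DMF, rt
Reagents that add atoms: tert-butyldimethylsilyl chloride, CC(C)(C)[Si](C)(C)Cl
Why: Selective O-silylation, since the secondary allylic alcohol reacts far faster than the tertiary C11 alcohol.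

Step 4
Reactants: 4 C1 silyl ether
Product: 5 C8 ketone (4-silyloxy-6-(2-hydroxypropan-2-yl)-3-methylcyclohex-2-en-1-one with silyloxy and side chain cis)
Conditions: Rh2(cap)4 (cap = caprolactamate, 1 mol%), t-BuOOH (70% in water), 1,2-dichloroethane, 40 °C
Reagents that add atoms: tert-butyl hydroperoxide, CC(C)(C)OO
Why: Dirhodium-catalysed allylic C–H oxidation with tert-butyl hydroperoxide should convert the only allylic methylene (C8) into the enone carbonyl, the C1–H being shielded by the silyl ether and the methyl C–H bonds being stronger.

Step 5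
Reactants: 5 C8 ketone
Product: 6 C8 alcohol with C8-OH and C7 side chain and C1 silyloxy group all on the lower face
Conditions: LiBH(s-Bu)3 (L-Selectride), THF, −78 °C
Reagents that add atoms: none
Why: Bulky-hydride 1,2-reduction (the β-carbon C10 is fully substituted) should occur from the face opposite the adjacent C7 hydroxyisopropyl group and so place the new C8 hydroxyl on the lower face, cis to the side chain.

Step 6
Reactants: 6 C8 alcohol
Product: 7 C8/C11 acetonide (cis-fused 1,3-dioxane) of the cyclohexene
Conditions: 2-methoxypropene, PPTS (cat.), CH2Cl2, 0 °C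
Reagents that add atoms: 2-methoxypropene, COC(C)=C
Why: Acid-catalysed acetalisation closes the six-membered isopropylidene acetal across the cis 1,3-diol (C8-OH and C11-OH) and protects both hydroxyls at once.

Step 7
Reactants: 7 cyclohexene acetonide
Product: 8 saturated acetonide with C10 methyl and C8-O and C7-C11 and C1 silyloxy all on the lower face
Conditions: H2 (1 atm), PtO2, EtOAc, rt
Reagents that add atoms: none
Why: Heterogeneous hydrogenation should occur from the upper face because both allylic oxygen substituents (C8, C1) and the C7 substituent lie on the lower face, so hydrogen adds to C10 from above and the C10 methyl ends on the lower face (all-cis); platinum is chosen to limit allylic C–O hydrogenolysis.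

Step 8
Reactants: 8 saturated silyl ether
Product: 9 C1 alcohol
Conditions: Bu4NF, THF, 0 °C to rt
Reagents that add atoms: none
Why: Fluoride-induced desilylation frees the C1 alcohol while C1 is still sp3, so the C10 centre cannot epimerise.

Step 9
Reactants: 9 C1 alcohol
Product: 10 C1 ketone (all-cis C7, C8, C10)
Conditions: Dess–Martin periodinane, NaHCO3, CH2Cl2, 0 °C to rt
Reagents that add atoms: none
Why: Dess–Martin oxidation under buffered, non-enolising conditions should give the ketone without epimerising the kinetically set C10 methyl centre.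

Step 10
Reactants: 10 C1 ketone
Product: 11 C1 exocyclic methylene compound (new carbon = C2)
Conditions: Zn, CH2Br2, TiCl4, THF (pre-formed reagent); 10, CH2Cl2, 0 °C to rt
Reagents that add atoms: dibromomethane, BrCBr
Why: Takai–Lombardo methylenation is non-basic and is the established way to methylenate epimerisable 2-alkylcyclohexanones without loss of the α-centre.

Step 11
Reactants: 11 exocyclic methylene compound
Product: 12 C6 allylic alcohol with C6-OH on the upper face
Conditions: SeO2 (cat.), t-BuOOH, CH2Cl2, rt
Reagents that add atoms: selenium dioxide (catalytic oxygen carrier), O=[Se]=O; tert-butyl hydroperoxide, CC(C)(C)OO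
Why: Selenium dioxide allylic hydroxylation (ene reaction then [2,3]-sigmatropic shift, as for exocyclic methylene terpenes) should functionalise the allylic methylene C6 in preference to the methine C10 and deliver oxygen from the less hindered upper face, anti to the C7 substituent.

Step 12
Reactants: 12 C6 allylic alcohol
Product: 13 C1 spiro-epoxide (epoxide oxygen on the upper face and its CH2 on the lower face) with C6 alcohol
Conditions: VO(acac)2 (cat.), t-BuOOH, CH2Cl2, 0 °C
Reagents that add atoms: tert-butyl hydroperoxide, CC(C)(C)OO
Why: Hydroxyl-directed vanadium-catalysed epoxidation delivers the epoxide oxygen to C1 syn to the C6 hydroxyl, which is also the sterically open upper face, and so fixes the C1–O bond opposite the C10 methyl group.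

Step 13
Reactants: 13 epoxy alcohol
Product: 14 spiro-epoxy C6 ketone
Conditions: Dess–Martin periodinane, NaHCO3, CH2Cl2, 0 °C
Reagents that add atoms: none
Why: Dess–Martin oxidation of the secondary C6 alcohol under neutral conditions should spare the epoxide and the epimerisable C7 centre.

Step 14
Reactants: 14 spiro-epoxy C6 ketone; 15 (E)-1-bromoprop-1-ene
Product: 18 C6 tertiary alcohol with (E)-propenyl on the upper face and hydroxyl on the lower face, via (E)-prop-1-enyllithium 16 (not isolated), via (E)-prop-1-enylcerium dichloride 17 (not isolated)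
Conditions: 15, t-BuLi (2 equiv), Et2O, −78 °C; CeCl3, THF, −78 °C; then 14, −78 °C
Reagents that add atoms: none
Why: Bromine–lithium exchange with retention of alkene geometry and transmetalation give a weakly basic organocerium that adds 1,2 to the hindered, enolisable ketone from the upper face, because the C7, C8 and C10 substituents and the epoxide methylene all shield the lower face.

Step 15
Reactants: 18 C6 tertiary alcohol
Product: 19 C6 tert-butyldimethylsilyl ether
Conditions: KN(SiMe3)2, THF, −78 °C; TBSOTf, −78 °C to −40 °C
Reagents that add atoms: tert-butyldimethylsilyl trifluoromethanesulfonate, CC(C)(C)[Si](C)(C)OS(=O)(=O)C(F)(F)F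
Why: O-silylation of the pre-formed potassium alkoxide at low temperature protects the tertiary hydroxyl without exposing the neighbouring spiro-epoxide to free Lewis acid (no semipinacol shift), and the bulky silyl group is chosen because it resists 1,2-oxygen-to-oxygen migration in the next two steps.

Step 16
Reactants: 19 C6 silyl ether spiro-epoxide
Product: 20 Cope substrate: C1 vinyl (lower face) and free C1 hydroxyl (upper face) next to C6 (E)-propenyl (upper face) and C6 silyloxy (lower face)
Conditions: Me3SI, n-BuLi, THF, −10 °C to rt
Reagents that add atoms: trimethylsulfonium iodide, C[S+](C)C.[I-]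
Why: Dimethylsulfonium methylide opens the spiro-epoxide at its methylene carbon and the resulting sulfonium alkoxide loses dimethyl sulfide (known one-carbon homologation of epoxides to allylic alcohols), which turns the epoxide into the vinyl carbinol with retention at C1.

Step 17
Reactants: 20 Cope substrate
Product: 23 cis-fused 1-hydroxyguaian-6-one acetonide, via ten-membered potassium enolate 21 (not isolated), via ten-membered keto silyl enol ether 22 (not isolated)
Conditions: KH, 18-crown-6, THF, 0 °C to rt; AcOH, −78 °C; CH2Cl2, BF3·OEt2 (excess), −78 °C to −40 °C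
Reagents that add atoms: none
Why: Proposed new method: deprotonation gives the C1 potassium alkoxide, whose charge-accelerated [3,3] shift (anionic oxy-Cope) runs through a chair transition state with vinyl and (E)-propenyl gauche and pseudo-equatorial and the two C–O bonds anti, forms C3–C4, breaks C1–C6 and leaves a ten-membered ring that holds a C1 enolate and a C5=C6 silyl enol ether; the closest known reactions are the oxy-Cope ring expansion of 1,2-dialkenylcyclohexanols to cyclodec-5-enones and the transannular aldol closure of cyclodecane-1,6-diones to hydroazulenols, and what is new is their union through a silyl enol ether that the rearrangement itself creates. Acetic acid at −78 °C turns the enolate into the C1 ketone and BF3·OEt2 then makes C5 add to C1 (transannular Mukaiyama aldol). Ring A (C1–C5) closes 5-exo-trig at the carbonyl carbon with the enol ether double bond exocyclic to the new ring, and ring B (C1, C5–C10) is the rest of the ten-membered ring. C4 is set in the chair transition state (propenyl methyl pseudo-equatorial, side defined by the C6 carbinol centre); C1 is set by the C1 carbinol centre of 20, because in the crossed conformer that the chair delivers C5 sits on the carbonyl face that C6 has just left and so takes the place of C6 while oxygen stays on the upper face, anti to the C10 methyl; C5 is set by the ring-trans enol ether, which offers only its inner face to C1 and so gives the cis ring fusion. The step needs regiocontrol among four possible transannular aldols, secured because only C5 is a silyl enol ether and only C1 a free ketone (the anti C–O bonds and the bulky silyl group suppress 1,2-silyl shift), and it needs ring closure before the ten-membered ring changes conformation, secured by adding the Lewis acid at −78 °C directly after the proton quench.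

Step 18
Reactants: 23 cis-fused 1-hydroxyguaian-6-one acetonide
Product: 24 C1 trimethylsilyl ether C5=C6 trimethylsilyl enol ether
Conditions: TMSOTf, Et3N, CH2Cl2, 0 °C
Reagents that add atoms: trimethylsilyl trifluoromethanesulfonate, C[Si](C)(C)OS(=O)(=O)C(F)(F)F
Why: Soft enolisation (silyl triflate and amine) silylates the tertiary alcohol and should give the thermodynamic silyl enol ether at C5=C6, because enolisation toward C7 would put the double bond exocyclic to the dioxane with the C11 gem-dimethyl group in allylic 1,3-strain against the silyloxy group.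

Step 19
Reactants: 24 bis-silyl compound
Product: 26 1-hydroxyguai-4-en-6-one acetonide, via C1 trimethylsilyl ether of the enone 25 (not isolated)
Conditions: Pd(OAc)2, MeCN, 40 °C; then citric acid, MeOH, 0 °C
Reagents that add atoms: none
Why: Saegusa–Ito oxidation, in which palladation of the enol ether at C5 from the lower face (anti to the C1 oxygen and the C4 methyl) places the metal syn to H4, the only β-hydrogen (C1 has none), so β-hydride elimination gives the C4=C5 enone and erases the C4 and C5 centres, after which mild acidic methanolysis removes the tertiary trimethylsilyl ether without base contact for the β-alkoxy ketone.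

Step 20
Reactants: 26 1-hydroxyguai-4-en-6-one acetonide
Product: 27 1,6-diol with C1-OH on the upper face and C6-OH on the lower face
Conditions: Me4NBH(OAc)3, AcOH/MeCN, −30 °C
Reagents that add atoms: none
Why: Evans–Saksena hydroxyl-directed reduction, in which the C1 hydroxyl binds boron and delivers hydride to the upper face of the C6 carbonyl (the face also left open by the C7 side chain), should give the 1,6-anti diol with the C6 hydroxyl on the lower face.

Step 21
Reactants: 27 1,6-diol
Product: 28 C6 tert-butyldimethylsilyl ether with free C1 hydroxyl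
Conditions: TBSOTf, 2,6-lutidine, CH2Cl2, −78 °C
Reagents that add atoms: tert-butyldimethylsilyl trifluoromethanesulfonate, CC(C)(C)[Si](C)(C)OS(=O)(=O)C(F)(F)F
Why: Selective silylation of the secondary allylic C6 alcohol over the tertiary ring-fusion C1 alcohol masks C6-OH for the allylic oxidation and the acylations.

Step 22
Reactants: 28 C6 silyl ether
Product: 29 1-hydroxy-6-silyloxyguai-4-en-3-one acetonide
Conditions: Rh2(cap)4 (1 mol%), t-BuOOH (70% in water), 1,2-dichloroethane, 40 °C
Reagents that add atoms: tert-butyl hydroperoxide, CC(C)(C)OO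
Why: Allylic C–H oxidation of the tetrasubstituted C4=C5 alkene should take place at the ring methylene C3, which is more accessible than the silyloxy-bearing C6–H and weaker than the methyl C–H bonds, and a chromium oxidant is avoided because the tertiary allylic C1 alcohol could undergo oxidative transposition.

Step 23
Reactants: 29 enone acetonide
Product: 30 C8,C11-diol (C6 silyl ether and C1 hydroxyl retained)
Conditions: PPTS, MeOH, 40 °C
Reagents that add atoms: none
Why: Acid-catalysed transacetalisation with methanol removes the acetonide, while the hindered secondary silyl ether should survive and the tertiary allylic alcohol should not ionise because its cation would be conjugated with the enone carbonyl.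

Step 24
Reactants: 30 C8,C11-diol; 31 angelic acid
Product: 33 C8 angelate, via angelic 2,4,6-trichlorobenzoic anhydride 32 (not isolated)
Conditions: 31, 2,4,6-trichlorobenzoyl chloride, Et3N, toluene, rt; then 30, 80 °C
Reagents that add atoms: none
Why: Yamaguchi mixed-anhydride esterification without a nucleophilic catalyst acylates the only secondary alcohol (C8) at the less hindered angeloyl carbonyl and avoids the Z-to-E isomerisation (angelate to tiglate) that acylpyridinium intermediates cause.

Step 25
Reactants: 33 C8 angelate
Product: 34 C8 angelate C11 acetate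
Conditions: Ac2O, DMAP, Et3N, CH2Cl2, rt to 40 °C
Reagents that add atoms: acetic anhydride, CC(=O)OC(C)=O
Why: DMAP-catalysed acetylation should select the side-chain tertiary alcohol (C11), which is far more accessible than the ring-fusion tertiary C1 alcohol flanked by C10, C2 and the sp2 C5.

Step 26
Reactants: 34 C8 angelate C11 acetate
Product: 35 target CNP0273287.1
Conditions: HF·pyridine, pyridine, THF, 0 °C to rt
Reagents that add atoms: none
Why: Buffered fluoride desilylation cleaves the C6 silyl ether under non-basic conditions, so neither acyl migration nor angelate isomerisation is expected.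

**Compound list**

1 | (R)-carvone | CC1=CC[C@H](CC1=O)C(C)=C | starting material
2 | (5R)-5-(2-hydroxypropan-2-yl)-2-methylcyclohex-2-en-1-one | CC1=CC[C@H](CC1=O)C(C)(C)O | intermediate
3 | (1R,5R)-5-(2-hydroxypropan-2-yl)-2-methylcyclohex-2-en-1-ol | CC1=CC[C@@H](C(C)(C)O)C[C@H]1O | intermediate
4 | C1 tert-butyldimethylsilyl ether of 3 | CC1=CC[C@@H](C(C)(C)O)C[C@H]1O[Si](C)(C)C(C)(C)C | intermediate
5 | C8 ketone (enone), silyloxy and side chain cis | CC1=CC(=O)[C@@H](C(C)(C)O)C[C@H]1O[Si](C)(C)C(C)(C)C | intermediate
6 | C8 alcohol, C8-OH/C7 side chain/C1-OSi all on the lower face | CC1=C[C@@H](O)[C@@H](C(C)(C)O)C[C@H]1O[Si](C)(C)C(C)(C)C | intermediate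
7 | C8/C11 acetonide of 6 | CC1(C)O[C@@H]2C=C(C)[C@H](O[Si](C)(C)C(C)(C)C)C[C@@H]2C(C)(C)O1 | intermediate
8 | saturated all-cis acetonide, C1 silyl ether | CC1(C)O[C@@H]2C[C@H](C)[C@H](O[Si](C)(C)C(C)(C)C)C[C@@H]2C(C)(C)O1 | intermediate
9 | C1 alcohol | CC1(C)O[C@@H]2C[C@H](C)[C@H](O)C[C@@H]2C(C)(C)O1 | intermediate
10 | C1 ketone | CC1(C)O[C@@H]2C[C@H](C)C(=O)C[C@@H]2C(C)(C)O1 | intermediate
11 | C1 exocyclic methylene compound | CC1(C)O[C@@H]2C[C@H](C)C(=C)C[C@@H]2C(C)(C)O1 | intermediate
12 | C6 allylic alcohol (OH on the upper face) | CC1(C)O[C@@H]2C[C@H](C)C(=C)[C@@H](O)[C@@H]2C(C)(C)O1 | intermediate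
13 | C1 spiro-epoxide (O on the upper face), C6 alcohol | CC1(C)O[C@@H]2C[C@H](C)[C@]3(CO3)[C@@H](O)[C@@H]2C(C)(C)O1 | intermediate
14 | spiro-epoxy C6 ketone | CC1(C)O[C@@H]2C[C@H](C)[C@]3(CO3)C(=O)[C@@H]2C(C)(C)O1 | intermediate
15 | (E)-1-bromoprop-1-ene | C/C=C/Br | starting material
16 | (E)-prop-1-enyllithium | C/C=C/[Li] | intermediate
17 | (E)-prop-1-enylcerium dichloride | C/C=C/[Ce](Cl)Cl | intermediate
18 | C6 tertiary alcohol, (E)-propenyl on the upper face, OH on the lower face | CC1(C)O[C@@H]2C[C@H](C)[C@]3(CO3)[C@@](O)(/C=C/C)[C@@H]2C(C)(C)O1 | intermediate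
19 | C6 tert-butyldimethylsilyl ether of 18 | CC1(C)O[C@@H]2C[C@H](C)[C@]3(CO3)[C@@](O[Si](C)(C)C(C)(C)C)(/C=C/C)[C@@H]2C(C)(C)O1 | intermediate
20 | Cope substrate: 1-vinyl-1-hydroxy-6-(E)-propenyl-6-silyloxy cyclohexane acetonide | CC1(C)O[C@@H]2C[C@H](C)[C@](O)(C=C)[C@@](O[Si](C)(C)C(C)(C)C)(/C=C/C)[C@@H]2C(C)(C)O1 | intermediate
21 | ten-membered potassium enolate (C1=C2 enolate, C5=C6 silyl enol ether, both ring-trans) | CC1(C)O[C@@H]2C[C@H](C)/C([O-])=C/C[C@@H](C)/C=C(\O[Si](C)(C)C(C)(C)C)[C@@H]2C(C)(C)O1.[K+] | intermediate
22 | ten-membered C1 ketone with C5=C6 silyl enol ether | CC1(C)O[C@@H]2C[C@H](C)C(=O)CC[C@@H](C)/C=C(\O[Si](C)(C)C(C)(C)C)[C@@H]2C(C)(C)O1 | intermediate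
23 | cis-fused 1-hydroxyguaian-6-one acetonide | CC1(C)O[C@@H]2C[C@H](C)[C@]3(O)CC[C@@H](C)[C@@H]3C(=O)[C@@H]2C(C)(C)O1 | intermediate
24 | C1 trimethylsilyl ether, C5=C6 trimethylsilyl enol ether | CC1(C)O[C@@H]2C[C@H](C)[C@]3(O[Si](C)(C)C)CC[C@@H](C)C3=C(O[Si](C)(C)C)[C@@H]2C(C)(C)O1 | intermediate
25 | C1 trimethylsilyl ether of the 4-en-6-one | CC1(C)O[C@@H]2C[C@H](C)[C@]3(O[Si](C)(C)C)CCC(C)=C3C(=O)[C@@H]2C(C)(C)O1 | intermediate
26 | 1-hydroxyguai-4-en-6-one acetonide | CC1(C)O[C@@H]2C[C@H](C)[C@]3(O)CCC(C)=C3C(=O)[C@@H]2C(C)(C)O1 | intermediate
27 | 1,6-diol (C1-OH upper, C6-OH lower face) | CC1(C)O[C@@H]2C[C@H](C)[C@]3(O)CCC(C)=C3[C@H](O)[C@@H]2C(C)(C)O1 | intermediate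
28 | C6 tert-butyldimethylsilyl ether of 27 | CC1(C)O[C@@H]2C[C@H](C)[C@]3(O)CCC(C)=C3[C@H](O[Si](C)(C)C(C)(C)C)[C@@H]2C(C)(C)O1 | intermediate
29 | 1-hydroxy-6-silyloxyguai-4-en-3-one acetonide | CC1(C)O[C@@H]2C[C@H](C)[C@]3(O)CC(=O)C(C)=C3[C@H](O[Si](C)(C)C(C)(C)C)[C@@H]2C(C)(C)O1 | intermediate
30 | C8,C11-diol (1,8,11-triol, C6 silyl ether) | O[C@@H]1C[C@H](C)[C@]2(O)CC(=O)C(C)=C2[C@H](O[Si](C)(C)C(C)(C)C)[C@@H]1C(C)(C)O | intermediate
31 | angelic acid | C/C=C(/C)C(=O)O | starting material
32 | angelic 2,4,6-trichlorobenzoic anhydride | C/C=C(/C)C(=O)OC(=O)c1c(Cl)cc(Cl)cc1Cl | intermediate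
33 | C8 angelate | C/C=C(/C)C(=O)O[C@@H]1C[C@H](C)[C@]2(O)CC(=O)C(C)=C2[C@H](O[Si](C)(C)C(C)(C)C)[C@@H]1C(C)(C)O | intermediate
34 | C8 angelate C11 acetate, C6 silyl ether | C/C=C(/C)C(=O)O[C@@H]1C[C@H](C)[C@]2(O)CC(=O)C(C)=C2[C@H](O[Si](C)(C)C(C)(C)C)[C@@H]1C(C)(C)OC(C)=O | intermediate
35 | CNP0273287.1 | C/C=C(/C)C(=O)O[C@@H]1C[C@H](C)[C@]2(O)CC(=O)C(C)=C2[C@H](O)[C@@H]1C(C)(C)OC(C)=O | target

**Step count and risks**

Total step count: 26. Longest linear sequence: 26 steps from (R)-carvone 1; 15 and 31 enter as purchased.

Steps most likely to fail: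

Step 17 (key step, proposed new method). The substrate has no strain-free chair, and the Cope-competent conformer carries the C6 silyloxy, C8 oxygen and C10 methyl groups syn-axial. The rearrangement may therefore be slow and give way to a [1,3] shift or to migration of the silyl group to the C1 alkoxide, which would exchange the roles of C1 and C6. The ten-membered ring may change conformation before it closes, so that facial selectivity at C1 is lost. The Lewis acid may be tied up by potassium acetate, crown ether and THF. Fallback (known chemistry), from 20 back to 23: the oxy-Cope ring expansion alone is run (KH, 18-crown-6, THF) and quenched with aqueous NH4Cl at −78 °C, so that the ten-membered keto silyl enol ether 22 is isolated. N-Bromosuccinimide then converts the enol ether regiospecifically into the 5-bromo ten-membered 1,6-diketone F1 (both C5 epimers are usable). SmI2 in THF at −78 °C generates the C5 samarium enolate, which adds to the C1 ketone across the ring in a chelated Reformatsky-type aldol and returns to the route at 23.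

Step 18. Enolisation may take place toward C7 instead of C5, followed in the next step by dehydrogenation into the dioxane ring or β-elimination of the C8 oxygen, so that the C4=C5 double bond is not formed selectively. Fallback, from 20 back to 26: 22 is isolated as above and treated with PhSCl at −78 °C to give the 5-(phenylthio) ten-membered 1,6-diketone F2. The sulfur-bearing C5–H is now the most acidic position, so LiN(SiMe3)2 (1 equiv, THF, −78 °C to −20 °C) should close C1–C5 to the 5-(phenylthio) aldol F3. mCPBA at −78 °C gives the sulfoxide F4, and warming in toluene (sulfoxide syn-elimination, which can only involve H4) gives the enone 26 directly.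

Step 22. Hydrogen abstraction may occur at the silyloxy-bearing C6–H or at the C4 methyl group instead of C3 (poor site selectivity), or the product may be over-oxidised. Fallback, from 26 back to 29, in which the site is fixed by conjugation: TMSOTf/Et3N converts 26 into the bis-trimethylsilyl dienol ether F5 (C5=C6 and C3=C4). Dimethyldioxirane followed by a citric acid wash (vinylogous Rubottom oxidation) gives the 3-hydroxy-4-en-6-one F6. Me4NBH(OAc)3 reduces C6 under direction of the C1 hydroxyl to the 1,3,6-triol F7. MnO2 oxidises the unhindered cyclopentenyl C3 carbinol selectively to the 3-keto-1,6-diol F8, and TBSOTf/2,6-lutidine at −78 °C silylates C6-OH to give 29.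

Further compounds
F1 | step 17 | 5-bromo ten-membered 1,6-diketone | CC1(C)O[C@@H]2C[C@H](C)C(=O)CC[C@@H](C)C(Br)C(=O)[C@@H]2C(C)(C)O1
F2 | step 18 | 5-(phenylthio) ten-membered 1,6-diketone | CC1(C)O[C@@H]2C[C@H](C)C(=O)CC[C@@H](C)C(Sc3ccccc3)C(=O)[C@@H]2C(C)(C)O1
F3 | step 18 | 5-(phenylthio) aldol (1-hydroxy-5-phenylthioguaian-6-one acetonide) | CC1(C)O[C@@H]2C[C@H](C)[C@]3(O)CC[C@@H](C)C3(Sc4ccccc4)C(=O)[C@@H]2C(C)(C)O1
F4 | step 18 | sulfoxide of F3 | CC1(C)O[C@@H]2C[C@H](C)[C@]3(O)CC[C@@H](C)C3(S(=O)c4ccccc4)C(=O)[C@@H]2C(C)(C)O1
F5 | step 22 | bis-trimethylsilyl dienol ether | CC1(C)O[C@@H]2C[C@H](C)[C@]3(O[Si](C)(C)C)CC=C(C)C3=C(O[Si](C)(C)C)[C@@H]2C(C)(C)O1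
F6 | step 22 | 3-hydroxy-4-en-6-one | CC1(C)O[C@@H]2C[C@H](C)[C@]3(O)CC(O)C(C)=C3C(=O)[C@@H]2C(C)(C)O1
F7 | step 22 | 1,3,6-triol | CC1(C)O[C@@H]2C[C@H](C)[C@]3(O)CC(O)C(C)=C3[C@H](O)[C@@H]2C(C)(C)O1
F8 | step 22 | 3-keto-1,6-diol | CC1(C)O[C@@H]2C[C@H](C)[C@]3(O)CC(=O)C(C)=C3[C@H](O)[C@@H]2C(C)(C)O1
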